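(The constants used here stand for no real mixture; the run is a simulation.)

Take one ratio, the stay in the vessel over the lifetime of the substrate, and reckon from it what share of the charge each flask turns.

    substrate → intermediate (k1 = 1.60 × 10⁻⁴ s⁻¹)
    intermediate ⇌ target (K2 = 0.608, k2 = 1.00 × 10⁻⁴ s⁻¹)
    substrate + target ⇌ idle adduct, settled at all times (K3 = 31 L mol⁻¹)
    intermediate → decomposed reagent (k4 = 6.75 × 10⁻⁶ s⁻¹)
    intermediate ⇌ isomer of the product (K5 = 2.1, k5 = 1.75 × 10⁻⁵ s⁻¹)
    intermediate → side product (k6 = 7.24 × 10⁻⁶ s⁻¹)

all flasks: substrate 0.050 M
- alpha: time 6.0 h; a closed flask charged with all of it at once and left for 6.0 h
- delta: a single well-mixed tank run continuously and read at steady state, 6.0 h in it on average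

- in percentages every species weighs as the substrate in it: one idle adduct counts as two
- for target the idle adduct is counted in
- the stated concentrations are those of everything mixed, before any reaction; amounts are the same in each set-up
- in an amount of target, one idle adduct counts as one target
- run time (alpha): 6.0 h

- the set-up with the highest amount of intermediate at the outlet or at the end, in percent of the substrate put in ("none" if the first two lie within 2 percentage points) (alpha / delta / none)
- amount of intermediate at the outlet or at the end, in percent of the substrate put in, alpha
- amount of intermediate at the outlet or at the end, in percent of the substrate put in, delta

Step 1. Set the idle adduct aside for this count. Take the lifetime of the substrate from its turning into intermediate: 1.74 h.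

Step 2. Take the stay, 6.0 h in alpha and 6.0 h on average (the residence time) in delta. It is longer than that lifetime. Divide the two: 3.46 is the turnover count, the stay over the lifetime of the substrate.

Step 3. Turn the count into fractions of the charge. The closed flask keeps e to the minus the count, so with the idle adduct set aside the count gives alpha a turned fraction of 0.968. The tank keeps one over one plus the count, so on the same footing it gives delta 0.776, less than alpha.

Step 4. Assume the intermediate takes the same share of turned substrate in both flasks. Then delta holds 0.801 of what alpha holds. My reckoning stops at this ratio: it points to alpha and gives no amounts.

Step 5. Set the forecast beside it. Noting that “the adduct holds back substrate”, it says alpha, with 0.412 of the charge as intermediate in alpha and 0.334 in delta.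

Step 6. Read the simulation: alpha, with 0.412 in alpha and 0.334 in delta.

Delta over alpha comes to 0.810, beside the 0.801 of the count, but that count rests on an assumed equal share, so test the share. Strike out the turning of intermediate into target, both ways: alpha then gives 0.604 and delta 0.478, a ratio of 0.791. Strike out instead just the way back from target to intermediate, and the order of the two flasks turns: delta minus alpha goes from −7.9 percentage points to 3.5 points.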